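**Retrosynthetic overview**

- Target 18 comes from the bis-MOM (2S)-flavanone 17, obtained by kinetic resolution of racemic flavanone 16. Ring C of 16 is opened at O1–C2 (oxa-Michael) to chalcone 15, and the C2–C3 bond is cut (Claisen–Schmidt) to acetophenone 13 and aldehyde 9.
- Aldehyde 9 comes from benzoate 7, which is cut at C2'–C3' and C4'–C5' into methyl coumalate 5 and ynol ether 4 (pyrone Diels–Alder with loss of CO2); 4 comes from methoxyacetylide and a homoallylic bromide.
- The strategy rests on ring B, a benzene with C1' (bonded to C2 of ring C), the 3-methylbut-3-enyl chain at C3' and OMe at C4' in a 1,3,4 pattern. This is the pattern that the C5 ester of the pyrone, the alkyl-bearing alkyne carbon and the oxygen-bearing alkyne carbon take up in a coumalate/1-alkoxyalkyne cycloaddition.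
- Ring order: ring B is built (step 2); ring A is bought as phloroacetophenone and prenylated at the future C8; ring C is closed last (step 8) and its C2 configuration is secured in step 9.

Key step: step 2

Remark: catalytic asymmetric oxa-Michael closure of unactivated 2'-hydroxychalcones is substrate-dependent in sense and level of induction, so ring C is closed without chiral control (step 8) and the 2S enantiomer is secured by kinetic resolution (step 9).

**Route**

Step 1
Reactants: 1 chloroacetaldehyde dimethyl acetal (2-chloro-1,1-dimethoxyethane); 2 homoallylic bromide 4-bromo-2-methylbut-1-ene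
Product: 4 ynol ether 1-methoxy-5-methylhex-5-en-1-yne, via sodium methoxyacetylide 3 (not isolated)
Conditions: NaNH2 (3.1 equiv), liq. NH3, −35 °C; then 2, Et2O co-solvent, −35 °C to rt as NH3 evaporates; solid NH4Cl quench; distillation
Reagents that add atoms: none
Why: Sodium amide removes HCl and methanol from the chloroacetal by twofold β-elimination and deprotonates the resulting methoxyacetylene (the classical alkoxyacetylide preparation), and the acetylide then displaces bromide from the primary bromide in an SN2 acetylide alkylation.

Step 2
Reactants: 5 methyl coumalate (methyl 2-oxo-2H-pyran-5-carboxylate); 4 ynol ether 1-methoxy-5-methylhex-5-en-1-yne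
Product: 7 methyl 4-methoxy-3-(3-methylbut-3-enyl)benzoate, via bicyclic lactone cycloadduct 6 (not isolated)
Conditions: 4 (1.5 equiv), toluene, 110 °C, sealed tube, N2
Reagents that add atoms: none
Why: Inverse-electron-demand Diels–Alder reaction in which the electron-poor 2-pyrone (diene carbons C3 to C6, lowered in energy by the lactone and the C5 ester) takes up the electron-rich alkyne across C3 and C6 to give the bridged lactone 6, which should lose CO2 by retro-[4+2] cycloreversion at the reaction temperature and so deliver the arene without any oxidation or elimination step. The closest known reaction type is the cycloaddition/decarboxylation of methyl coumalate with ynamines, ketene acetals and enol ethers to para-substituted benzoates. Ring B is closed by an intermolecular [4+2] cycloaddition that joins four pyrone carbons to the two alkyne carbons (new bonds C2'–C3' and C4'–C5'), and the two bridgehead stereocentres of 6 vanish on aromatisation, so no stereocentre has to be controlled. The step needs regioselectivity, which the polarisation of both partners secures: the nucleophilic alkyl-bearing carbon of the ynol ether bonds to C6, the most electrophilic terminus of the pyrone, and the oxygen-bearing carbon bonds to C3, which places OMe para and the side chain meta to the ester. It also needs chemoselectivity for the alkyne over the 1,1-disubstituted alkene of the side chain, which is not electron-rich enough to engage the pyrone at this temperature, and a methyl ynol ether has no β-hydrogen on its O-alkyl group, so it cannot fragment to a ketene by a retro-ene path on heating.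

Step 3
Reactants: 7 methyl 4-methoxy-3-(3-methylbut-3-enyl)benzoate
Product: 8 [4-methoxy-3-(3-methylbut-3-enyl)phenyl]methanol
Conditions: i-Bu2AlH (DIBAL-H, 2.5 equiv), CH2Cl2, −78 °C to 0 °C; aq. Rochelle salt
Reagents that add atoms: none
Why: Hydride reduction of the aryl ester by DIBAL-H goes through the aldehyde to the benzylic alcohol and leaves the isolated 1,1-disubstituted alkene and the aryl methyl ether untouched.

Step 4
Reactants: 8 [4-methoxy-3-(3-methylbut-3-enyl)phenyl]methanol
Product: 9 4-methoxy-3-(3-methylbut-3-enyl)benzaldehyde
Conditions: activated MnO2 (10 equiv), CH2Cl2, rt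
Reagents that add atoms: none
Why: Activated MnO2 oxidises benzylic alcohols selectively to aldehydes without over-oxidation and does not touch the alkene.

Step 5
Reactants: 10 2,4,6-trihydroxyacetophenone; 11 prenyl bromide (1-bromo-3-methylbut-2-ene)
Product: 12 1-[2,4,6-trihydroxy-3-(3-methylbut-2-enyl)phenyl]ethanone
Conditions: DBU (1.0 equiv), 11 (1.0 equiv, slow addition), THF, rt
Reagents that add atoms: none
Why: C-alkylation of the ambident phloroglucinol-type phenoxide by the allylic bromide (a Friedel–Crafts-like C-allylation) places the prenyl group on a ring CH, and since C3 and C5 are equivalent only one mono-C-prenyl isomer can form, O-prenyl and di-C-prenyl products being removed by chromatography.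

Step 6
Reactants: 12 1-[2,4,6-trihydroxy-3-(3-methylbut-2-enyl)phenyl]ethanone
Product: 13 1-[2-hydroxy-4,6-bis(methoxymethoxy)-3-(3-methylbut-2-enyl)phenyl]ethanone
Conditions: MOMCl (2.2 equiv), i-Pr2NEt (3 equiv), CH2Cl2, 0 °C to rt
Reagents that add atoms: chloromethyl methyl ether (MOMCl), COCCl
Why: MOM ether formation (base-mediated O-alkylation) should take place first at the free 4-OH and then at the less hindered of the two carbonyl-chelated hydroxyls (6-OH), leaving free the 2-OH that is both hydrogen-bonded to the acetyl group and flanked by the prenyl group, which is the oxygen that must later close ring C next to the prenyl substituent.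

Step 7
Reactants: 13 1-[2-hydroxy-4,6-bis(methoxymethoxy)-3-(3-methylbut-2-enyl)phenyl]ethanone; 9 4-methoxy-3-(3-methylbut-3-enyl)benzaldehyde
Product: 15 (E)-1-[2-hydroxy-4,6-bis(methoxymethoxy)-3-(3-methylbut-2-enyl)phenyl]-3-[4-methoxy-3-(3-methylbut-3-enyl)phenyl]prop-2-en-1-one, via aldol adduct 14 (not isolated)
Conditions: KOH (50% aq.), EtOH, rt
Reagents that add atoms: none
Why: Claisen–Schmidt (crossed aldol) condensation in which the acetophenone enolate adds to the non-enolisable aldehyde and the aldol adduct loses water by an E1cB path to give the conjugated E-enone, the MOM ethers and both alkenes being stable to aqueous hydroxide.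

Step 8
Reactants: 15 the (E)-chalcone of step 7
Product: 16 racemic 5,7-bis(methoxymethoxy)-2-[4-methoxy-3-(3-methylbut-3-enyl)phenyl]-8-(3-methylbut-2-enyl)chroman-4-one
Conditions: NaOAc (5 equiv), EtOH, reflux
Reagents that add atoms: none
Why: Intramolecular oxa-Michael addition (6-endo-trig) of the 2'-phenoxide to the enone under mild acetate catalysis closes ring C; only the prenyl-flanked 2'-oxygen is free, so the prenyl group can end up only at C8, and C2 forms as the racemate because nothing in the substrate or medium is chiral.

Step 9
Reactants: 16 racemic bis-MOM flavanone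
Product: 17 (2S)-5,7-bis(methoxymethoxy)-2-[4-methoxy-3-(3-methylbut-3-enyl)phenyl]-8-(3-methylbut-2-enyl)chroman-4-one
Conditions: Cp*RhCl[(R,R)-TsDPEN] (1 mol%), HCO2H/Et3N 5:2, EtOAc, rt, stopped a little beyond half conversion; chromatography
Reagents that add atoms: none
Why: Kinetic resolution by Noyori-type asymmetric transfer hydrogenation, in which the (R,R)-catalyst should transfer hydride to the carbonyl face that leads to a 4R alcohol, which in the 2R ketone is the open face anti to the C2 aryl group (matched, giving the cis-2R,4R alcohol), so that the 2R enantiomer is consumed and the 2S ketone, whose C2 centre is not touched, is recovered with an enantiomeric purity that rises with conversion.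

Step 10
Reactants: 17 (2S)-bis-MOM flavanone
Product: 18 (2S)-5,7-dihydroxy-2-[4-methoxy-3-(3-methylbut-3-enyl)phenyl]-8-(3-methylbut-2-enyl)chroman-4-one
Conditions: HCl (1 M in MeOH), rt to 40 °C, stopped when 17 is consumed
Reagents that add atoms: none
Why: Acid-catalysed transacetalisation to methanol cleaves both aryl MOM ethers under conditions mild enough that the prenyl and isopropenyl alkenes should not be protonated, and the C2 stereocentre, which epimerises only through base-induced ring opening, is retained.

**Compound list**

1 | chloroacetaldehyde dimethyl acetal | COC(CCl)OC | starting material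
2 | 4-bromo-2-methylbut-1-ene | C=C(C)CCBr | starting material
3 | sodium methoxyacetylide | [Na+].[C-]#COC | intermediate (not isolated)
4 | 1-methoxy-5-methylhex-5-en-1-yne | COC#CCCC(C)=C | intermediate
5 | methyl coumalate | COC(=O)C1=COC(=O)C=C1 | starting material
6 | methyl 8-methoxy-7-(3-methylbut-3-enyl)-3-oxo-2-oxabicyclo[2.2.2]octa-5,7-diene-6-carboxylate (racemic) | O=C1OC2C(C(=O)OC)=CC1C(OC)=C2CCC(C)=C | intermediate (not isolated)
7 | methyl 4-methoxy-3-(3-methylbut-3-enyl)benzoate | C=C(C)CCc1cc(C(=O)OC)ccc1OC | intermediate
8 | [4-methoxy-3-(3-methylbut-3-enyl)phenyl]methanol | C=C(C)CCc1cc(CO)ccc1OC | intermediate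
9 | 4-methoxy-3-(3-methylbut-3-enyl)benzaldehyde | C=C(C)CCc1cc(C=O)ccc1OC | intermediate
10 | 2,4,6-trihydroxyacetophenone | CC(=O)c1c(O)cc(O)cc1O | starting material
11 | prenyl bromide (1-bromo-3-methylbut-2-ene) | CC(C)=CCBr | starting material
12 | 1-[2,4,6-trihydroxy-3-(3-methylbut-2-enyl)phenyl]ethanone | CC(=O)c1c(O)cc(O)c(CC=C(C)C)c1O | intermediate
13 | 1-[2-hydroxy-4,6-bis(methoxymethoxy)-3-(3-methylbut-2-enyl)phenyl]ethanone | CC(=O)c1c(OCOC)cc(OCOC)c(CC=C(C)C)c1O | intermediate
14 | 3-hydroxy-1-[2-hydroxy-4,6-bis(methoxymethoxy)-3-(3-methylbut-2-enyl)phenyl]-3-[4-methoxy-3-(3-methylbut-3-enyl)phenyl]propan-1-one (racemic) | C=C(C)CCc1cc(C(O)CC(=O)c2c(OCOC)cc(OCOC)c(CC=C(C)C)c2O)ccc1OC | intermediate (not isolated)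
15 | (E)-1-[2-hydroxy-4,6-bis(methoxymethoxy)-3-(3-methylbut-2-enyl)phenyl]-3-[4-methoxy-3-(3-methylbut-3-enyl)phenyl]prop-2-en-1-one | C=C(C)CCc1cc(/C=C/C(=O)c2c(OCOC)cc(OCOC)c(CC=C(C)C)c2O)ccc1OC | intermediate
16 | racemic 5,7-bis(methoxymethoxy)-2-[4-methoxy-3-(3-methylbut-3-enyl)phenyl]-8-(3-methylbut-2-enyl)chroman-4-one | C=C(C)CCc1cc(C2CC(=O)c3c(OCOC)cc(OCOC)c(CC=C(C)C)c3O2)ccc1OC | intermediate
17 | (2S)-5,7-bis(methoxymethoxy)-2-[4-methoxy-3-(3-methylbut-3-enyl)phenyl]-8-(3-methylbut-2-enyl)chroman-4-one | C=C(C)CCc1cc([C@@H]2CC(=O)c3c(OCOC)cc(OCOC)c(CC=C(C)C)c3O2)ccc1OC | intermediate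
18 | (2S)-5,7-dihydroxy-2-[4-methoxy-3-(3-methylbut-3-enyl)phenyl]-8-(3-methylbut-2-enyl)chroman-4-one | C=C(C)CCc1cc([C@@H]2CC(=O)c3c(O)cc(O)c(CC=C(C)C)c3O2)ccc1OC | target

**Step count**

Total: 10 steps. Longest linear sequence: 8 steps (1, 2, 3, 4, 7, 8, 9, 10).

**Steps most likely to fail**

Step 2. The cycloaddition may be slower than thermal oligomerisation of the ynol ether, or conjugate addition at C6 of the pyrone may not be followed by ring closure, so that little arene forms. The fallback gives up ring construction for this compound and makes the aryl–alkyl bond by cross-coupling. It sets out from 2: zinc insertion (Zn dust, LiCl, THF) gives 3-methylbut-3-enylzinc bromide F1. Negishi coupling of F1 with bought methyl 3-bromo-4-methoxybenzoate (COC(=O)c1ccc(OC)c(Br)c1) under Pd(OAc)2/SPhos in THF then gives benzoate 7, where it rejoins the route.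

Step 1. E2 loss of HBr from the homoallylic bromide, whose β-hydrogens are allylic, may outrun substitution under the strongly basic acetylide and amide. The fallback carries the side chain as a ketal that has no allylic β-hydrogens and unveils the alkene after ring B is built. It sets out from 1: acetylide 3 is generated as in step 1 and alkylated with bought 2-(2-bromoethyl)-2-methyl-1,3-dioxolane (CC1(CCBr)OCCO1) to give 2-(4-methoxybut-3-ynyl)-2-methyl-1,3-dioxolane F2. Cycloaddition of F2 with 5 under the conditions of step 2, with loss of CO2, gives methyl 4-methoxy-3-[2-(2-methyl-1,3-dioxolan-2-yl)ethyl]benzoate F3. Deketalisation (PPTS, acetone/H2O) gives methyl 4-methoxy-3-(3-oxobutyl)benzoate F4, and Wittig methylenation (Ph3P=CH2 from Ph3PCH3Br and KOt-Bu, THF, 0 °C), which is faster at the ketone than at the ester, gives 7, where it rejoins the route.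

Step 9. The rate difference between the two enantiomers may be too small at this hindered ketone, which is flanked by the peri 5-OMOM group, so that the recovered ketone is not enriched enough at acceptable conversion. The fallback sets the C2 centre during ring closure instead. It sets out from chalcone 15, which is cyclised by enantioselective intramolecular oxa-Michael addition with a cinchona-derived bifunctional thiourea (the 3,5-bis(trifluoromethyl)phenyl thiourea of 9-amino-9-deoxy-epi-quinine, or its quinidine-derived pseudoenantiomer, toluene, rt). The thiourea binds the enone carbonyl and the quinuclidine nitrogen deprotonates the phenol. Both pseudoenantiomers are available, so the sense can be matched to 2S after a trial, and the product is 17, where it rejoins the route.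

**Further compounds**

F1 | step 2 | 3-methylbut-3-enylzinc bromide | C=C(C)CC[Zn]Br
F2 | step 1 | 2-(4-methoxybut-3-ynyl)-2-methyl-1,3-dioxolane | COC#CCCC1(C)OCCO1
F3 | step 1 | methyl 4-methoxy-3-[2-(2-methyl-1,3-dioxolan-2-yl)ethyl]benzoate | COC(=O)c1ccc(OC)c(CCC2(C)OCCO2)c1
F4 | step 1 | methyl 4-methoxy-3-(3-oxobutyl)benzoate | COC(=O)c1ccc(OC)c(CCC(C)=O)c1
F0 | step 9 | none | none
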